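**No reading there.** No run reaches the ends of the question. The readings begin at 20.0 s and stop at 2.50 min, but the ratio is wanted earlier, at 6.0 s, and later, at 6.0 min. So we need a rule that carries across time.

in all of them: starting material 2.6 M
- summer: protic impurity 1.3 M; the very flask that is asked about, followed so far
- autumn: protic impurity 2 M; run made earlier
- flask: protic impurity 1.30 M; time 6.0 min

- summer (time / s: isomer of the product / %, target / %): 20.0: 1.8, 6.7; 40.0: 4.5, 12.4; 50.0: 5.3, 14.7; 80.0: 7.0, 21.1; 90.0: 8.0, 24.4; 120: 9.6, 30.0
- autumn (time / min: isomer of the product / %, target / %): 0.417: 2.5, 7.7; 0.833: 4.3, 14.6; 1.33: 7.0, 21.7; 1.50: 7.1, 24.0; 2.00: 9.3, 29.0; 2.50: 10.8, 34.7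

(standard deviation of a reading: 0.5 percentage points)

- a reading or a percentage of target counts all its forms, free or not

1. ratio of isomer of the product to target at 6.0 s
2. ratio of isomer of the product to target at 50 s
3. ratio of isomer of the product to target at 6.0 min

**Main step.** If starting material went to target and nowhere else, no isomer of the product would form and the ratio would be nil.

**Second path.** Now add a first-order path from starting material to isomer of the product, side by side with the first. Both paths draw on the same c(starting material), so the ratio of amounts stays constant from the start. We take this constant as the branching ratio, the selectivity factor: isomer formed per target formed, read from the last readings of both runs pooled, 0.315. The earliest summer reading gives 0.269, but it rests on 1.8% of isomer, read with a scatter of 0.5 percentage points.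

**The rest.** The autumn run has more c(protic impurity), 2 M against 1.3 M. Its last reading gives 0.311, and summer's gives 0.320. A target reading counts every form of target, so a form leaving solution stays in the count. We therefore commit to 0.315 at each asked time.

**The forecast.** It says 0.32, 0.32 and 0.35. The last stands above our number, on its own grounds: “This is a guess, so I skew the estimate and range upward”.

**The result.** The flask gives 0.322, 0.331 and 0.314, and the forecast is right within the tolerance. The half-life of isomer of the product for going back through its own step is 27 min, longer than 6.0 min. The branching ratio times the flask's target at 6.0 min, 55.4%, gives 17.5% of isomer; the flask holds 17.4%. A flat ratio is what the forecast would need to be wrong about, and a later time in this flask shows that: at 60.0 min the branching ratio times the target gives 22.8% of isomer of the product, more than the 11.2% the flask holds.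

    starting material + protic impurity → quenched substrate (k = 0.0240 M⁻¹ min⁻¹)
    crystals ⇌ target, rate k2*(cs2 - [target]) while solid is left; crystals form when [target] > cs2 (solubility = 0.0640 M, k = 7.60 min⁻¹)
    starting material ⇌ target (K = 0.970, k = 0.210 min⁻¹)
    starting material ⇌ isomer of the product (K = 2.60, k = 0.0670 min⁻¹)

**Second flask.** The neighbour charged with 0.65 M of starting material holds 49.6% of target at 6.0 min, so the branching ratio gives 15.6% of isomer and a ratio of 0.315. The computed neighbour has 18.3% of isomer and a ratio of 0.368, higher than the branching ratio.

The earlier runs and the new flask are simulated with constants of no real substance; the scatter is artificial.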